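**Plan**
1. Numbering used throughout: trione ring C1(benzoyl)–C2(=O)–C3–C4(=O)–C5(geranyl)–C9(=O); second ring C5–C6H2–C7H–C8Me2–C1.
2. Retrosynthesis: the carbinol O–H is cut back to a nitroxide ether; then the cyclopentane bond CMe2–CH(carbinyl) and the C3–CH bond of the homoadamantane are cut in one radical cascade, giving a bicyclo[3.3.1]nonane-2,4,9-trione with prenyl groups at C3 and at C7 (endo).
3. Enabling feature: C3 is the central carbon of the enolised C2/C4 1,3-diketone, lies directly under the endo C7 prenyl group and carries its own prenyl group, so one C3 radical can join both alkenes.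
4. Further cuts: C3–prenyl (allylic alkylation); the C7 side chain (olefination of an endo aldehyde released by retro-aldol from an adamantane alcohol); then C5–C6, C1–C8 and C3–C10 of that adamantane (dearomatising annulation of 3-geranyl-2,4,6-trihydroxybenzophenone with a five-carbon enal acetate).
5. Forward order: enal reagent; C-geranylation; annulation (ring C5–C8/C1 and the temporary adamantane ring); retro-aldol/olefination, 1,4-hydrogenation, C3 prenylation; cascade (both seven-membered rings, then the cyclopentane); N–O cleavage.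
6. Stereochemistry: C5 (and with it C1) from the chiral phase-transfer catalyst; C7 endo from the adamantane; C3, the ring-fusion CH and the carbinyl CH from the cage, the C8 gem-dimethyl group and a chair-like 5-exo closure in the cascade.

Key step: step 9

Assumption: the pseudoenantiomer of the step 5 catalyst that gives the C5 configuration drawn is fixed in a first screen, and the route is written for it.

**Route**

Step 1
Reactants: 1 diethyl 2-(propan-2-ylidene)propanedioate
Product: 2 2-(propan-2-ylidene)propane-1,3-diol
Conditions: i-Bu2AlH (4.5 equiv), CH2Cl2, −78 → 0 °C; aq. KNaC4H4O6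
Reagents that add atoms: none
Why: 1,2-reduction of both conjugated esters to allylic alcohols by i-Bu2AlH, the tetrasubstituted alkene disfavouring conjugate hydride addition, with no stereocentre formed.

Step 2
Reactants: 2 2-(propan-2-ylidene)propane-1,3-diol
Product: 4 2-(hydroxymethyl)-3-methylbut-2-en-1-yl acetate, via cyclic orthoester 3 (not isolated)
Conditions: MeC(OMe)3 (1.3 equiv), pyridinium p-toluenesulfonate (5 mol %), CH2Cl2, 25 °C; then H2O, 25 °C
Reagents that add atoms: trimethyl orthoacetate COC(C)(OC)OC; water O
Why: orthoester exchange gives the six-membered cyclic orthoester, whose mild hydrolysis opens to the monoacetate only (1,3-diol monoacylation through a cyclic orthoester), the two hydroxyl groups being equivalent so that no regio- or stereochemical question arises.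

Step 3
Reactants: 4 2-(hydroxymethyl)-3-methylbut-2-en-1-yl acetate
Product: 5 2-formyl-3-methylbut-2-en-1-yl acetate
Conditions: MnO2 (15 equiv), CH2Cl2, 25 °C
Reagents that add atoms: none
Why: MnO2 oxidises the allylic primary alcohol to the enal (allylic alcohol oxidation) and leaves the allylic acetate untouched, with no stereocentre formed.

Step 4
Reactants: 6 2,4,6-trihydroxybenzophenone; 7 geranyl bromide
Product: 8 3-geranyl-2,4,6-trihydroxybenzophenone
Conditions: 7 (1.0 equiv), KOH (1.1 equiv), H2O, 0 → 25 °C
Reagents that add atoms: none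
Why: C-alkylation of the phloroglucinol anion by the allylic bromide in water (phenolate C-allylation by SN2) should stop at the mono-geranyl stage with one equivalent of bromide and keeps the E alkene.

Step 5
Reactants: 8 3-geranyl-2,4,6-trihydroxybenzophenone; 5 2-formyl-3-methylbut-2-en-1-yl acetate
Product: 11 adamantane alcohol 1-benzoyl-5-geranyl-10-hydroxy-8,8-dimethyladamantane-2,4,9-trione (C3–H; C10 links C3 to C7; carbinol centre not controlled), via dearomatised enal 9 (not isolated), via bicyclic aldehyde 10 (not isolated)
Conditions: O-allyl-N-(9-anthracenylmethyl)cinchonidinium or -cinchoninium bromide (10 mol %; pseudoenantiomer chosen for the drawn C5 configuration), CsOH·H2O (4 equiv), 4 Å molecular sieves, CH2Cl2, −50 → −20 °C; then 1 M HCl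
Reagents that add atoms: none
Why: enantioselective alkylative dearomatisation–annulation under phase-transfer catalysis, in which conjugate addition–elimination of the geranyl-bearing ring carbon to 5 sets C5 inside the chiral ion pair, the benzoyl-bearing carbon then adds to the β,β-dimethyl enal (C1–C8) and C3 closes on the endo aldehyde by aldol addition, so that C1, C7 and C3 follow from C5 through the cage and only attack at the geranyl-bearing carbon can give an adamantane because C3 carries hydrogen.

Step 6
Reactants: 11 adamantane alcohol; 12 diethyl (2-methylprop-2-en-1-yl)phosphonate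
Product: 14 1-benzoyl-5-geranyl-4-hydroxy-8,8-dimethyl-7-endo-[(1E)-3-methylbuta-1,3-dienyl]bicyclo[3.3.1]non-3-ene-2,9-dione, via potassium diketonate 13 (not isolated)
Conditions: 12 (4 equiv), KN(SiMe3)2 (5 equiv), THF, −78 °C; add 11; −78 → 0 °C; aq. NH4Cl
Reagents that add atoms: none
Why: KN(SiMe3)2 turns 11 into its potassium alkoxide, which undergoes retro-aldol cleavage of C3–C10 with the 1,3-diketone enolate as leaving group to give the potassium diketonate 13 of the endo aldehyde, whose formyl group is trapped at once by Horner–Wadsworth–Emmons olefination with the allylic phosphonate anion to give the E diene, C7 keeping the endo configuration fixed in the adamantane.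

Step 7
Reactants: 14 the 7-endo-dienyl bicycle
Product: 15 1-benzoyl-5-geranyl-4-hydroxy-8,8-dimethyl-7-endo-prenylbicyclo[3.3.1]non-3-ene-2,9-dione (C3–H)
Conditions: H2 (4 atm), (η6-C10H8)Cr(CO)3 (20 mol %), THF, 45 °C
Reagents that add atoms: none
Why: 1,4-hydrogenation of the s-cis-accessible 1,3-diene on the chromium tricarbonyl fragment gives the prenyl alkene directly, while the isolated geranyl alkenes and the s-trans-locked enolised diketone cannot bind in the required η4 mode, and no stereocentre changes.

Step 8
Reactants: 15 the C3–H bicycle; 16 prenyl acetate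
Product: 17 1-benzoyl-5-geranyl-4-hydroxy-8,8-dimethyl-3-prenyl-7-endo-prenylbicyclo[3.3.1]non-3-ene-2,9-dione
Conditions: 16 (1.05 equiv), Pd(PPh3)4 (5 mol %), DBU (1.1 equiv), THF, 25 °C
Reagents that add atoms: none
Why: Tsuji–Trost allylic alkylation, in which the soft enolate of the 2-unsubstituted 1,3-diketone attacks the 1,1-dimethyl-π-allyl palladium complex at its unsubstituted terminus to give the linear C3 prenyl group, O-allylation being reversible under the catalyst and no stereocentre being formed.

Step 9
Reactants: 17 the 3,7-diprenyl bicycle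
Product: 19 O-(2,2,6,6-tetramethylpiperidin-1-yl) ether of the target tertiary alcohol, via C3 alkoxyamine 18 (not isolated)
Conditions: TEMPO (1.2 equiv), PhI(OAc)2 (0.6 equiv), THF, −78 → 0 °C; then degassed, argon, 65 °C
Reagents that add atoms: TEMPO (2,2,6,6-tetramethylpiperidin-1-oxyl) CC1(C)CCCC(C)(C)N1[O]
Why: The oxoammonium ion made from TEMPO and PhI(OAc)2 aminoxylates the enol at C3, and on warming the weak, crowded C3–O bond of 18 homolyses reversibly, so the 1,3-diketone radical is released while free nitroxide stays scarce (persistent radical effect); the closest known reaction types are oxidative radical cyclisations of prenylated acylphloroglucinol diketones and thermal alkoxyamine radical cyclisations. The C3 radical adds to the CH terminus of the endo C7 prenyl group in a 7-exo-trig closure that completes both seven-membered rings of the homoadamantane, the tertiary radical so formed adds to the CH terminus of the C3 prenyl group in a 5-exo-trig closure that completes the cyclopentane, and the new tertiary radical is captured by the nitroxide. C3 can bond only on its endo face because the cage holds the alkene beneath it; the ring-fusion CH is controlled by the C8 gem-dimethyl group, which makes the C7–CH2 bond lean toward C6 so that, with an allylic hydrogen eclipsing the alkene, the CMe2 terminus turns to the C2/C8 flank; the carbinyl-bearing CH comes from a chair-like 5-exo transition state that puts the incipient C(Me)2 radical on the outer face, trans to the CH2 that links the ring-fusion CH to C7. The step needs each cyclisation to outrun radical capture and the C3 radical to choose the C7 prenyl group: the dormant alkoxyamine keeps the nitroxide scarce, the bridgehead geranyl and benzoyl groups are equatorial on the trione ring and cannot reach C3, and the unstabilised tertiary alkyl–O bond of 19 should hold at 65 °C, making 19 the sink.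

Step 10
Reactants: 19 the nitroxide ether
Product: 20 target CNP0164095.2
Conditions: Zn dust (20 equiv), AcOH/THF/H2O (3:1:1), 50 °C
Reagents that add atoms: none
Why: reductive N–O cleavage of the alkoxyamine by zinc in acetic acid frees the tertiary alcohol without touching the non-enolisable ketones or the alkenes, and no stereocentre is affected.

**Compound list**
1 | diethyl 2-(propan-2-ylidene)propanedioate | CCOC(=O)C(=C(C)C)C(=O)OCC | starting material
2 | 2-(propan-2-ylidene)propane-1,3-diol | CC(C)=C(CO)CO | intermediate
3 | 2-methoxy-2-methyl-5-(propan-2-ylidene)-1,3-dioxane | COC1(C)OCC(=C(C)C)CO1 | intermediate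
4 | 2-(hydroxymethyl)-3-methylbut-2-en-1-yl acetate | CC(C)=C(CO)COC(C)=O | intermediate
5 | 2-formyl-3-methylbut-2-en-1-yl acetate | CC(C)=C(C=O)COC(C)=O | intermediate
6 | 2,4,6-trihydroxybenzophenone | O=C(c1ccccc1)c1c(O)cc(O)cc1O | starting material
7 | geranyl bromide | CC(C)=CCC/C(C)=C/CBr | starting material
8 | 3-geranyl-2,4,6-trihydroxybenzophenone | CC(C)=CCC/C(C)=C/Cc1c(O)cc(O)c(C(=O)c2ccccc2)c1O | intermediate
9 | dearomatised enal: 4-benzoyl-6-geranyl-6-(2-formyl-3-methylbut-2-enyl)-3,5-dihydroxycyclohexa-2,4-dien-1-one | CC(C)=CCC/C(C)=C/C[C@@]1(CC(C=O)=C(C)C)C(=O)C=C(O)C(C(=O)c2ccccc2)=C1O | intermediate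
10 | bicyclic aldehyde: 1-benzoyl-5-geranyl-4-hydroxy-8,8-dimethyl-2,9-dioxobicyclo[3.3.1]non-3-ene-7-endo-carbaldehyde | CC(C)=CCC/C(C)=C/C[C@@]12C[C@@H](C=O)C(C)(C)[C@](C(=O)c3ccccc3)(C2=O)C(=O)C=C1O | intermediate
11 | adamantane alcohol: 1-benzoyl-5-geranyl-10-hydroxy-8,8-dimethyladamantane-2,4,9-trione (C3–H; carbinol centre undefined) | CC(C)=CCC/C(C)=C/C[C@]12C[C@@H]3C(C)(C)[C@](C(=O)c4ccccc4)(C1=O)C(=O)[C@@H](C3O)C2=O | intermediate
12 | diethyl (2-methylprop-2-en-1-yl)phosphonate | CC(=C)CP(=O)(OCC)OCC | starting material
13 | potassium diketonate: potassium 1-benzoyl-7-endo-formyl-5-geranyl-8,8-dimethyl-2,9-dioxobicyclo[3.3.1]non-3-en-4-olate | CC(C)=CCC/C(C)=C/C[C@@]12C[C@@H](C=O)C(C)(C)[C@](C(=O)c3ccccc3)(C2=O)C(=O)C=C1[O-].[K+] | intermediate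
14 | 7-endo-[(1E)-3-methylbuta-1,3-dienyl] bicycle (C3–H) | CC(C)=CCC/C(C)=C/C[C@@]12C[C@@H](/C=C/C(C)=C)C(C)(C)[C@](C(=O)c3ccccc3)(C2=O)C(=O)C=C1O | intermediate
15 | 7-endo-prenyl bicycle (C3–H) | CC(C)=CCC/C(C)=C/C[C@@]12C[C@@H](CC=C(C)C)C(C)(C)[C@](C(=O)c3ccccc3)(C2=O)C(=O)C=C1O | intermediate
16 | prenyl acetate | CC(C)=CCOC(C)=O | starting material
17 | 1-benzoyl-5-geranyl-4-hydroxy-8,8-dimethyl-3-prenyl-7-endo-prenylbicyclo[3.3.1]non-3-ene-2,9-dione | CC(C)=CCC/C(C)=C/C[C@@]12C[C@@H](CC=C(C)C)C(C)(C)[C@](C(=O)c3ccccc3)(C2=O)C(=O)C(CC=C(C)C)=C1O | intermediate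
18 | C3 alkoxyamine: 2,4,9-triketo form of 17 with the piperidinyloxy group exo and the prenyl group endo at C3 | CC(C)=CCC/C(C)=C/C[C@@]12C[C@@H](CC=C(C)C)C(C)(C)[C@](C(=O)c3ccccc3)(C2=O)C(=O)[C@](CC=C(C)C)(ON4C(C)(C)CCCC4(C)C)C1=O | intermediate
19 | O-(2,2,6,6-tetramethylpiperidin-1-yl) ether of the target tertiary alcohol | CC(C)=CCC/C(C)=C/C[C@@]12C[C@H]3C[C@@H]4C(C)(C)[C@@H](C(C)(C)ON5C(C)(C)CCCC5(C)C)C[C@]4(C1=O)C(=O)[C@@](C(=O)c1ccccc1)(C2=O)C3(C)C | intermediate
20 | CNP0164095.2 | CC(C)=CCC/C(C)=C/C[C@@]12C[C@H]3C[C@@H]4C(C)(C)[C@@H](C(C)(C)O)C[C@]4(C1=O)C(=O)[C@@](C(=O)c1ccccc1)(C2=O)C3(C)C | target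

**Totals**
Total step count: 10. Longest linear sequence: 9 steps (steps 1, 2, 3, 5, 6, 7, 8, 9, 10).

**Steps most likely to fail**

Step 5. Alkylation at the unsubstituted ring carbon of 8 competes with dearomatising alkylation at the geranyl-bearing carbon and drains material into a rearomatised side product; the enantioselectivity may also erode. Fallback: from 8, the free ring carbon is prenylated first (prenyl bromide, aq. KOH) to give 3-geranyl-5-prenyl-2,4,6-trihydroxybenzophenone F1. The same annulation with 5 then gives the C3-prenyl adamantane alcohol F2; no bias is expected between the geranyl- and prenyl-bearing carbons, so the isomer with the two chains exchanged must be removed by chromatography here. Retro-aldol/Horner–Wadsworth–Emmons olefination with 12 gives the C3-prenyl diene F3, and 1,4-hydrogenation over (η6-C10H8)Cr(CO)3 returns to the route at 17.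

Step 9. The first tertiary radical may be captured by the nitroxide before the cyclopentane closes, the hindered final radical may disproportionate instead of coupling, or the CMe2 terminus may swing to the C6 flank in the 7-exo addition. Fallback: from 17, oxidative radical cyclisation with Mn(OAc)3·2H2O and Cu(OAc)2·H2O in degassed AcOH ends by oxidative elimination and gives the isopropenyl homoadamantane F4. Mukaiyama hydration (Co(acac)2, PhSiH3, O2, i-PrOH), stopped at partial conversion so that the more reactive 1,1-disubstituted alkene is hydrated ahead of the trisubstituted geranyl alkenes, then returns to the route at 20.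

Step 6. The liberated aldehyde may epimerise at C7 before olefination (leading into the exo series), or the phosphonate anion may be consumed by the ring ketones. Fallback: from 11, retro-aldol with organocerium addition (CH2=CHMgBr, CeCl3, THF, −78 °C) gives the 7-endo allylic alcohol F5. Acetylation (Ac2O, pyridine, DMAP) gives the diacetate F6, whose enol acetate masks C3. Formate reduction of the allylic acetate (Pd(PPh3)4, HCO2NH4) followed by K2CO3/MeOH gives the 7-endo-allyl bicycle F7. Cross-metathesis with 2-methyl-2-butene (second-generation Grubbs catalyst) returns to the route at 15.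

**Further compounds**
F1 | step 5 | 3-geranyl-5-prenyl-2,4,6-trihydroxybenzophenone | CC(C)=CCC/C(C)=C/Cc1c(O)c(CC=C(C)C)c(O)c(C(=O)c2ccccc2)c1O
F2 | step 5 | 1-benzoyl-5-geranyl-10-hydroxy-8,8-dimethyl-3-prenyladamantane-2,4,9-trione | CC(C)=CCC/C(C)=C/C[C@]12C[C@@H]3C(C)(C)[C@](C(=O)c4ccccc4)(C1=O)C(=O)[C@@](CC=C(C)C)(C3O)C2=O
F3 | step 5 | 3-prenyl-7-endo-[(1E)-3-methylbuta-1,3-dienyl] analogue of 17 | CC(C)=CCC/C(C)=C/C[C@@]12C[C@@H](/C=C/C(C)=C)C(C)(C)[C@](C(=O)c3ccccc3)(C2=O)C(=O)C(CC=C(C)C)=C1O
F4 | step 9 | isopropenyl analogue of 20 (prop-1-en-2-yl in place of 2-hydroxypropan-2-yl) | CC(C)=CCC/C(C)=C/C[C@@]12C[C@H]3C[C@@H]4C(C)(C)[C@@H](C(C)=C)C[C@]4(C1=O)C(=O)[C@@](C(=O)c1ccccc1)(C2=O)C3(C)C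
F5 | step 6 | 7-endo-(1-hydroxyprop-2-enyl) bicycle (C3–H; carbinol centre undefined) | CC(C)=CCC/C(C)=C/C[C@@]12C[C@@H](C(O)C=C)C(C)(C)[C@](C(=O)c3ccccc3)(C2=O)C(=O)C=C1O
F6 | step 6 | diacetate of F5 (allylic acetate and C4 enol acetate) | CC(C)=CCC/C(C)=C/C[C@@]12C[C@@H](C(OC(C)=O)C=C)C(C)(C)[C@](C(=O)c3ccccc3)(C2=O)C(=O)C=C1OC(C)=O
F7 | step 6 | 7-endo-allyl bicycle (C3–H) | CC(C)=CCC/C(C)=C/C[C@@]12C[C@@H](CC=C)C(C)(C)[C@](C(=O)c3ccccc3)(C2=O)C(=O)C=C1O
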